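The constants used here are made up; the flask was simulated.

Two questions stand over this flask: how much target with its crystals is there at the end, and how near saturation does the dissolved gas stand then?

    gas phase ⇌ dissolved gas, rate k1*(csat - [dissolved gas]) (k1 = 8.02 /h, csat = 48 mM)
    substrate + dissolved gas → target (k2 = 242 /M/h)
    dissolved gas + target → over-reacted product (k3 = 9.96 /M/h)
    crystals ⇌ target, rate k4*(cs4 - [target]) while solid is left; crystals form when [target] > cs4 (cs4 = 35 mM, k4 = 1.58 /h)
    target → over-reaction product (k5 = 0.166 /h)
    2 substrate → homo dimer (k6 = 0.0828 /M/h)

substrate 1.5 M; gas phase 48 mM (held); time 20 h

* how much target and crystals together there is at 20 h, in percent of the substrate charged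
* concentration of dissolved gas in solution at 20 h, in percent of saturation

- percentages count the substrate that a species holds: one homo dimer counts as two
- target is meant together with its crystals
- two of one species on the left: rate k times its square, two consumed each time
- solid, in amounts per volume of the solution: crystals
- at the start none of the gas is dissolved
- run time (flask): 20 h

The odd thing is that the constant of the step from substrate and dissolved gas to target, the gas step, is 2920 times that of the dimer step, and still I expect about half of the substrate used at the start to go to homo dimer. The two numbers go together because the substrate at its charge removes dissolved gas at 363 /h, faster than the transfer coefficient 8.02 /h can refill it, so the gas step runs near the feed, 8.02 /h times 48 mM, which is 0.385 M/h, while c(substrate) stays well above 0.0331 M; over that stretch transfer is its rate-limiting step. The dimer step needs no gas and consumes substrate at 0.373 M/h at the charge. The dimer rate over the feed is then 0.968; this split ratio, a selectivity factor, holds no time, and it falls with the square of c(substrate).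

The share of substrate going to homo dimer at any moment of that stretch is the ratio over one plus the ratio: 49.2% at the start, 19.5% at mid-charge, falling towards nil as c(substrate) nears zero. Simpson's rule over that fall gives 21.2% of the charge, leaving 78.8% to become target. My reckoning ends there; I put no number on what target loses to its two further steps. The forecast goes further, to 47% and 97%, and its ground is this: “Gas uptake is limited by mass transfer”.

The flask gives 49.0% and 97.0% at 20 h, both within the forecast's margin, and its homo dimer holds 21.7% against the 21.2% reckoned from the split ratio 0.968. In the neighbour charged with 0.60 M of substrate, time held, the ratio drops to 0.155, and the same average gives 4.72%. That neighbour's homo dimer holds 5.25% of its own charge at 20.0 h, and its target with crystals stands at 29.8%, against 49.0% in the flask.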